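**Remark on the chemistry:** all four carbinol carbons of the dibromo tetraol 16 are taken as (S), which corresponds to two anti-1,3-diols and, after closure, to the 2,4-cis relationship in each chroman of 17; the 1,3-diketones 14 and 15 are drawn as diketo tautomers although they should exist largely as chelated enols; flavonoid numbering is used (O1, C2, C3, C4, C4a, C5 to C8, C8a; ring B primed), unit 1 being the 7-methoxy flavanone and unit 2 the 5,7-dihydroxy flavanone.

## Structural features

The target is an unsymmetrical biflavanone in which two 2-arylchroman-4-one units are joined by a single diaryl ether oxygen between C3' of ring B of unit 1 and C4' of ring B of unit 2. Unit 1 carries 5-OH and 7-OMe on ring A and a 4'-OH next to the ether oxygen, whereas unit 2 carries 5-OH and 7-OH and a para-disubstituted ring B. The only stereocentres are the two C2 atoms, both (S), each benzylic and bonded to O1; they lie far apart, separated by both rings B, so neither can direct the other and each has to be set by a reagent. The finished rings C are fragile: base, and more slowly acid, opens a flavanone by retro-oxa-Michael reaction to the 2'-hydroxychalcone, which racemises C2, and the benzylic C2–O1 bond is open to hydrogenolysis and ionisation. The real difficulty is therefore to set two identical, distant and configurationally labile benzylic centres and to carry them through ring closure, while five phenolic oxygens, one of them methylated, and two different rings A are told apart on an unsymmetrical linker. The key step exploits the fact that in each unit O1 bridges the stereogenic C2 and the aromatic C8a, so ring C can be closed at O1–C8a from a C2 carbinol of fixed configuration, with C4 held as a carbinol so that neither a carbonyl-activated C3–H nor a ring-opening path exists during the closure.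

## Logic of the disconnections

**19 from 18.** The four benzylic O–CH2 bonds at O5 and O4' of unit 1 and at O5 and O7 of unit 2 are cut. Cutting here leaves one neutral deprotection as the last operation, so that no base meets a finished flavanone. The gain is that 18 needs no further differentiation of its oxygens: four carry the same group and the fifth already carries its methyl. The forward step must remove four aryl benzyl ethers and spare the benzylic C2–O1 bonds and the two carbonyl groups.

**18 from 17.** No skeletal bond is cut; the two C4 carbonyl groups are traced back to C4–H carbinols. The reason is that at the carbinol level there is no carbonyl-activated C3–H and no retro-oxa-Michael opening, so a basic ring closure becomes permissible. The gain is a ring-forming step that cannot racemise C2. The forward oxidation must be non-basic and buffered, because the C4 hydroxyls sit on very electron-rich rings.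

**17 from 16.** The two O1–C8a bonds are cut, one in each unit. These bonds do not involve the stereocentres, which is the reason for cutting there. Both heterocycles vanish and an acyclic tetraol remains whose configuration a catalyst can set. The forward step must choose the C2 hydroxyl over the C4 hydroxyl in each unit and must leave the C2–O bond intact.

**16 from 15.** The four carbinol C–H bonds at C2 and C4 of both units are removed. Both 1,3-diols then come from achiral 1,3-diketones, and one chiral catalyst can set the two distant C2 centres with the same sense. The gain is a precursor without any stereocentre. The forward reduction must be catalyst-controlled at both C2 carbonyls and must also reach the hindered ring A carbonyls, whose configuration is of no consequence.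

**15 from 14 and 4.** The C2–C3 bond of unit 1 is cut, between the ester carbon of 14 and the acetyl methyl carbon of 4. The hindered carbonyl of 4 can only serve as the nucleophile and the unhindered ester of 14 as the electrophile, which fixes the polarity. The gain is the removal of ring A of unit 1 as a simple acetophenone. The diketone already present in 14 must stay inert as its enolate, and the electron-rich ester must still acylate.

**14 from 12 and 7, through 13.** The C2–C3 bond of unit 2 is cut in the same way. The two ring B carbonyl carbons are told apart by their level of activation, acid chloride in 13 against methyl ester, so no functional-group change is needed once a diketone is present. The gain is the removal of ring A of unit 2. The forward acylation must go at carbon and at low temperature so that the methyl ester is untouched.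

**12 from 11.** The O–C bond of the tert-butyl ester is cut. This releases the one carboxyl group that is to be activated first. The gain is that both ring B carbonyl carbons can be carried as esters through the ether formation. The forward acidolysis must spare the methyl ester and the aryl benzyl ether.

**11 from 9 and 10.** The diaryl ether bond O–C4' of ring B of unit 2 is cut. The ester para to fluorine in 10 activates the substitution and is also the future C2 of unit 2. Two monocyclic pieces result. The phenoxide of 9 must not transesterify or saponify either ester, which is why 10 carries the bulky tert-butyl ester.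

**9 from 8.** The benzyl O–C bond at O4' is cut. This leaves a commercial catechol ester. The gain is that no separate protection of the 3-hydroxyl is needed. The forward alkylation must select the more acidic hydroxyl para to the ester and leave the 3-hydroxyl free for the ether linkage.

**4 from 3.** The benzyl O–C bond at O5 of unit 1 is cut. The free ortho-hydroxyl would otherwise consume base and deactivate the enolate in the condensation. The gain is a phenol that arises directly from the acylation step. The forward alkylation must overcome the hydrogen bond to the carbonyl.

**3 from 1, through 2.** The acetyl–aryl C–C bond is cut and the O–CH3 bond ortho to the carbonyl is restored. This places bromine at the future C8a, methoxy at C7 and a free oxygen at C5 in one operation. The gain is a symmetrical commercial arene. The acylation must go ortho to bromine and para to one methoxy group, and only the chelated methoxy group may be demethylated.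

**7 from 6.** The two benzyl O–C bonds at O5 and O7 of unit 2 are cut. Both hydroxyls receive the same group because both are free in the target. The gain is a simple dihydroxy acetophenone. The alkylation must also reach the hydrogen-bonded ortho-hydroxyl.

**6 from 5.** The acetyl–aryl C–C bond is cut. The resorcinol pattern directs acylation para to one hydroxyl and ortho to the other. The gain is a commercial symmetrical bromoresorcinol. The acylation must go next to bromine and not between the two hydroxyls.

## Other disconnections considered

Alternative 1: The cut removes two bonds of ring B of unit 2, C3'–C4' and C5'–C6', so this benzene ring is grown instead of bought.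
- **Forward key step:** the aryl ethynyl ether A1, made from the ring B phenol of unit 1 with its aldehyde masked as a dioxolane, would react with methyl coumalate A2 in an inverse-electron-demand Diels–Alder reaction. Extrusion of carbon dioxide then aromatises the new ring and gives the diaryl ether A3.
- **In favour:** the conditions are neutral and thermal, no base and no activated fluoroarene are needed, and A2 is cheap. The para pattern follows from the polarisation of the partners, the nucleophilic terminal alkyne carbon of A1 adding to C6 of A2.
- **Where it is better:** the two carbon handles of A3, an acetal and an ester, differ in oxidation level from the outset. The two esters of 11 have to be told apart by acidolysis in step 7.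
- **Against:** the ring that is built is a plain para-disubstituted benzene that 10 supplies ready-made. Acetal formation, conversion of a phenol into an ethynyl ether with strong base, and the cycloaddition cost three or four steps where steps 5 and 6 reach 11 in two. Aryl ynol ethers such as A1 are also sensitive to heat and acid.
- **Comparison:** on mechanism the pericyclic sequence is about as dependable as the substitution of step 6, so the two are equal there. On structure it solves the smallest problem of the molecule, since neither the stereocentres nor the rings C are addressed and chemistry like steps 8 to 13 would still be needed. On step economy it is longer.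

Alternative 2: The cut takes ring A of unit 1 apart at C5–C6, C7–C8 and C4a–C5, with C8–C8a arising in the preceding rearrangement.
- **Forward key step:** the precursor A4 is an enantiopure 2-aryl-2,3-dihydropyran-4-one with a diazoacetyl group at the future C8a. Blue light would trigger a Wolff rearrangement. The ketene function so released, conjugated with the ring double bond, would combine on warming with methoxyacetylene A5 by [2+2] cycloaddition, four-electron ring opening, six-electron ring closure and tautomerisation (Danheiser benzannulation) to give A6.
- **In favour:** three carbon–carbon bonds form in one operation, and A6 is one hydrogenolysis away from 19.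
- **Where it is better:** the 5-hydroxyl comes from the ketene carbon and the 7-methoxy group from A5. No selective demethylation as in step 1 and no protecting group at O5 of unit 1 are needed.
- **Against:** the stereocentre must exist before the annulation, in a vinylogous ester that can open by elimination on warming. The thermal part of the cascade would run on a molecule that already contains the finished, heat- and base-sensitive flavanone of unit 2 with a free 5-hydroxyl. A5 is volatile and unstable. A4 needs an enantioselective dihydropyranone synthesis and a diazo installation on an advanced intermediate. Only one of the two units benefits.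
- **Comparison:** on mechanism the cascade is richer but carries more hazards. On structure it addresses one ring A and neither ring C of the other unit. On step economy the chosen plan, which sets both stereocentres in one catalytic step and closes both heterocycles in one step, should be clearly shorter.

Alternative 3: The cut is C2–C3 in both units.
- **Forward key step:** the achiral bis(diazoketone) A7 has a diazoacetyl group on each ring A, ortho to the benzylic ether oxygen that becomes O1. Under the catalyst A9, dirhodium tetrakis(N-phthaloyl-tert-leucinate), as whichever enantiomer leads to (S) at both C2 atoms, it would lose dinitrogen twice. Each rhodium-bound carbene carbon would insert into the benzylic C2–H bond, a 1,6-insertion activated by the oxygen and the aryl group, to give A8.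
- **Where it is better:** both stereocentres and both rings C arise in the same catalytic event from an achiral precursor assembled by two Williamson etherifications, and A8 is already at the ketone level. The chosen plan needs separate steps for stereocentre formation (step 10), ring closure (step 11) and reoxidation (step 12).
- **Against:** carbenes from terminal diazoketones are very reactive and discriminate poorly between enantiotopic hydrogens. High enantioselectivity with A9 is established for stabilised diazo compounds closing five-membered rings, not for this six-membered closure.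
- **Further against:** the ether oxygen of A7 is placed to attack the carbene carbon, and ylide formation with benzyl shift would lead to a benzofuranone skeleton. Addition to the electron-rich arenes is a second diversion.
- **Further against:** two independent events with imperfect selectivity would give diastereomers that are hard to separate. The diazoketones must be made from hindered 2,6-dioxygenated benzoic acids, and the silyl ethers at O5 of A8 must later be removed without base.
- **Comparison:** on structure and step economy this is the most attractive plan on paper. On mechanism it rests on selectivities that are not secured, whereas each step of the chosen plan follows an established reaction class.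

Key step: step 11

## Route

Step 1
Reactants: 1 1-bromo-3,5-dimethoxybenzene
Product: 3 1-(2-bromo-6-hydroxy-4-methoxyphenyl)ethan-1-one, via dimethoxy ketone 2 (not isolated)
Conditions: AcCl (1.2 equiv), AlCl3 (3 equiv), CH2Cl2, 0 °C to reflux; aq. HCl
Reagents that add atoms: acetyl chloride, CC(=O)Cl
Why: Friedel–Crafts acylation should go at C2 of 1, para to one methoxy group and ortho to the other, not at the more crowded position between the two methoxy groups; excess AlCl3 then removes only the methyl group ortho to the new carbonyl, by chelation-assisted demethylation.

Step 2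
Reactants: 3 1-(2-bromo-6-hydroxy-4-methoxyphenyl)ethan-1-one
Product: 4 1-[2-(benzyloxy)-6-bromo-4-methoxyphenyl]ethan-1-one
Conditions: BnBr (1.2 equiv), K2CO3 (2 equiv), DMF, 60 °C
Reagents that add atoms: benzyl bromide, BrCc1ccccc1
Why: Williamson ether synthesis; in DMF the phenoxide of the chelated ortho-hydroxy ketone is alkylated at oxygen, and the ketone and the aryl bromide are inert.

Step 3
Reactants: 5 5-bromoresorcinol
Product: 6 1-(2-bromo-4,6-dihydroxyphenyl)ethan-1-one
Conditions: AcOH, ZnCl2 (1.5 equiv), 130 °C
Reagents that add atoms: acetic acid, CC(=O)O
Why: Nencki reaction (Friedel–Crafts acylation by acetic acid under ZnCl2); attack should occur para to one hydroxyl and ortho to the other, as with resorcinol and orcinol, since the position between the two hydroxyls is less reactive.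

Step 4
Reactants: 6 1-(2-bromo-4,6-dihydroxyphenyl)ethan-1-one
Product: 7 1-[2,4-bis(benzyloxy)-6-bromophenyl]ethan-1-one
Conditions: BnBr (2.5 equiv), K2CO3 (3 equiv), DMF, 70 °C
Reagents that add atoms: benzyl bromide, BrCc1ccccc1
Why: Double Williamson ether synthesis; excess halide and warming in DMF also alkylate the hydrogen-bonded ortho-hydroxyl.

Step 5
Reactants: 8 methyl 3,4-dihydroxybenzoate
Product: 9 methyl 4-(benzyloxy)-3-hydroxybenzoate
Conditions: BnBr (1.05 equiv), NaHCO3 (1.5 equiv), NaI (cat.), DMF, 40 °C
Reagents that add atoms: benzyl bromide, BrCc1ccccc1
Why: Regioselective Williamson ether synthesis; the hydroxyl para to the ester is the more acidic, so a weak base ionises and alkylates it selectively.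

Step 6
Reactants: 9 methyl 4-(benzyloxy)-3-hydroxybenzoate; 10 tert-butyl 4-fluorobenzoate
Product: 11 methyl 4-(benzyloxy)-3-[4-(tert-butoxycarbonyl)phenoxy]benzoate
Conditions: 10 (1.2 equiv), K2CO3 (2 equiv), DMSO, 110 °C
Reagents that add atoms: none
Why: Nucleophilic aromatic substitution; the phenoxide of 9 adds para to the ester of 10 and fluoride leaves from the Meisenheimer adduct, while the bulky tert-butyl ester resists transesterification by the phenoxide.

Step 7
Reactants: 11 methyl 4-(benzyloxy)-3-[4-(tert-butoxycarbonyl)phenoxy]benzoate
Product: 12 4-[2-(benzyloxy)-5-(methoxycarbonyl)phenoxy]benzoic acid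
Conditions: TFA, CH2Cl2 (1:4), 0 °C to rt
Reagents that add atoms: none
Why: Acidolysis of the tert-butyl ester by loss of the tert-butyl cation as isobutene; the methyl ester and the aryl benzyl ether are stable to these conditions.

Step 8
Reactants: 12 4-[2-(benzyloxy)-5-(methoxycarbonyl)phenoxy]benzoic acid; 7 1-[2,4-bis(benzyloxy)-6-bromophenyl]ethan-1-one
Product: 14 methyl 4-(benzyloxy)-3-(4-{3-[2,4-bis(benzyloxy)-6-bromophenyl]-3-oxopropanoyl}phenoxy)benzoate, via acid chloride 13 (not isolated)
Conditions: (COCl)2 (1.5 equiv), DMF (cat.), CH2Cl2, 0 °C to rt, evaporate; 7 (2.1 equiv), LiN(SiMe3)2 (2.1 equiv), THF, −78 °C, then 13, −78 to −30 °C; 1 M HCl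
Reagents that add atoms: none
Why: Acid chloride formation, then Claisen-type C-acylation of the lithium enolate of 7; the second equivalent of enolate converts the product into its diketonate, which stops further acylation, and the surplus 7 is recovered. At −78 °C the methyl ester does not react.

Step 9
Reactants: 14 methyl 4-(benzyloxy)-3-(4-{3-[2,4-bis(benzyloxy)-6-bromophenyl]-3-oxopropanoyl}phenoxy)benzoate; 4 1-[2-(benzyloxy)-6-bromo-4-methoxyphenyl]ethan-1-one
Product: 15 1-[2-(benzyloxy)-6-bromo-4-methoxyphenyl]-3-[4-(benzyloxy)-3-(4-{3-[2,4-bis(benzyloxy)-6-bromophenyl]-3-oxopropanoyl}phenoxy)phenyl]propane-1,3-dione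
Conditions: 4 (1.3 equiv), LiN(SiMe3)2 (3.5 equiv), THF, −78 °C to rt; 1 M HCl
Reagents that add atoms: none
Why: Crossed Claisen condensation; the diketone of 14 is deprotonated first and is inert as its enolate, the enolate of 4 adds to the methyl ester, and deprotonation of the new diketone drives the reaction, while the hindered carbonyl of 4 disfavours self-condensation.

Step 10
Reactants: 15 1-[2-(benzyloxy)-6-bromo-4-methoxyphenyl]-3-[4-(benzyloxy)-3-(4-{3-[2,4-bis(benzyloxy)-6-bromophenyl]-3-oxopropanoyl}phenoxy)phenyl]propane-1,3-dione
Product: 16 (1S,3S)-1-[2-(benzyloxy)-6-bromo-4-methoxyphenyl]-3-[4-(benzyloxy)-3-(4-{(1S,3S)-3-[2,4-bis(benzyloxy)-6-bromophenyl]-1,3-dihydroxypropyl}phenoxy)phenyl]propane-1,3-diol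
Conditions: RuCl(p-cymene)[(S,S)-TsDPEN] (10 mol%), HCO2H (8 equiv), Et3N (12 equiv), EtOAc, 40 °C
Reagents that add atoms: none
Why: Noyori–Ikariya asymmetric transfer hydrogenation; hydride and proton pass from the ruthenium hydride and the ligand N–H to each aryl ketone in an outer-sphere transition state in which the aryl group sits under the arene ligand, so the (S,S) ligand should give the (S) carbinol at all four carbons. The second reduction in each unit is again catalyst-controlled, which leads to the anti-diols, and the amine-rich medium avoids ionisation of the electron-rich benzylic carbinols.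

Step 11
Reactants: 16 (1S,3S)-1-[2-(benzyloxy)-6-bromo-4-methoxyphenyl]-3-[4-(benzyloxy)-3-(4-{(1S,3S)-3-[2,4-bis(benzyloxy)-6-bromophenyl]-1,3-dihydroxypropyl}phenoxy)phenyl]propane-1,3-diol
Product: 17 (2S,4S)-5-(benzyloxy)-2-[4-(benzyloxy)-3-{4-[(2S,4S)-5,7-bis(benzyloxy)-4-hydroxy-3,4-dihydro-2H-chromen-2-yl]phenoxy}phenyl]-7-methoxy-3,4-dihydro-2H-chromen-4-ol
Conditions: Pd(OAc)2 (10 mol%), 2-(di-tert-butylphosphino)-1,1'-binaphthyl (12 mol%), Cs2CO3 (3 equiv), degassed toluene, 80 °C
Reagents that add atoms: none
Why: Zerovalent palladium, generated from Pd(OAc)2 and the bulky biaryl di-tert-butylphosphine, should add oxidatively to each C8a–Br bond; the C2 hydroxyl then binds the divalent arylpalladium centre, Cs2CO3 removes its proton, and C(sp2)–O reductive elimination from the seven-membered aryl(alkoxo)palladium chelate forms O1–C8a. The closest known reaction type is the intramolecular Buchwald–Hartwig etherification of secondary alcohols carrying an ortho-bromoaryl group, which gives chromans from enantioenriched carbinols without loss of configuration. Each ring C closes as a six-membered ring, formally 6-exo at the sp2 carbon C8a since the breaking C8a–Br bond lies outside the new ring, and the two closures are independent events in one flask. No new stereocentre is formed: C2 stays (S) because only O–H and C–Br bonds are broken, and C4 stays (S) as a spectator, so each unit becomes the 2,4-cis flavan-4-ol. The selectivity needed is C2–OH over C4–OH, and ring size secures it, because the C4 alkoxide can only form a five-membered chelate whose reductive elimination would give a strained four-membered ring. The electron-rich, hindered ligand speeds reductive elimination relative to β-hydride elimination from either palladium alkoxide, which is the main competing path. Since C4 is a carbinol, there is no carbonyl-activated C3–H and the carbonate base has no way to open the ring or to racemise C2.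

Step 12
Reactants: 17 (2S,4S)-5-(benzyloxy)-2-[4-(benzyloxy)-3-{4-[(2S,4S)-5,7-bis(benzyloxy)-4-hydroxy-3,4-dihydro-2H-chromen-2-yl]phenoxy}phenyl]-7-methoxy-3,4-dihydro-2H-chromen-4-ol
Product: 18 (2S)-5-(benzyloxy)-2-[4-(benzyloxy)-3-{4-[(2S)-5,7-bis(benzyloxy)-4-oxo-3,4-dihydro-2H-chromen-2-yl]phenoxy}phenyl]-7-methoxy-2,3-dihydro-4H-chromen-4-one
Conditions: Dess–Martin periodinane (3 equiv), pyridine (6 equiv), CH2Cl2, 0 °C to rt; 17 used after filtration through Et3N-washed silica
Reagents that add atoms: none
Why: Dess–Martin oxidation of the two secondary benzylic carbinols by ligand exchange at iodine and loss of the carbinol hydrogen; pyridine buffers the acetic acid, which matters because the C4 hydroxyls sit on trioxygenated rings and would ionise under acid. The C2 centres are not touched.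

Step 13
Reactants: 18 (2S)-5-(benzyloxy)-2-[4-(benzyloxy)-3-{4-[(2S)-5,7-bis(benzyloxy)-4-oxo-3,4-dihydro-2H-chromen-2-yl]phenoxy}phenyl]-7-methoxy-2,3-dihydro-4H-chromen-4-one
Product: 19 7-O-methyltetrahydroochnaflavone, (2S)-2-[3-{4-[(2S)-5,7-dihydroxy-4-oxo-3,4-dihydro-2H-chromen-2-yl]phenoxy}-4-hydroxyphenyl]-5-hydroxy-7-methoxy-2,3-dihydro-4H-chromen-4-one
Conditions: H2 (1 atm), Pd/C (10%), EtOAc–THF (1:1), rt, stopped at full debenzylation
Reagents that add atoms: none
Why: Catalytic hydrogenolysis of the four aryl benzyl ethers under neutral conditions, which offer no retro-oxa-Michael path; the cyclic benzylic C2–O1 bonds and the aryl ketones react much more slowly than O-benzyl groups.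

## Compound list

1 | 1-bromo-3,5-dimethoxybenzene | COc1cc(Br)cc(OC)c1 | starting material
2 | 1-(2-bromo-4,6-dimethoxyphenyl)ethan-1-one | CC(=O)c1c(Br)cc(OC)cc1OC | intermediate
3 | 1-(2-bromo-6-hydroxy-4-methoxyphenyl)ethan-1-one | CC(=O)c1c(O)cc(OC)cc1Br | intermediate
4 | 1-[2-(benzyloxy)-6-bromo-4-methoxyphenyl]ethan-1-one | CC(=O)c1c(Br)cc(OC)cc1OCc1ccccc1 | intermediate
5 | 5-bromoresorcinol | Oc1cc(O)cc(Br)c1 | starting material
6 | 1-(2-bromo-4,6-dihydroxyphenyl)ethan-1-one | CC(=O)c1c(O)cc(O)cc1Br | intermediate
7 | 1-[2,4-bis(benzyloxy)-6-bromophenyl]ethan-1-one | CC(=O)c1c(Br)cc(OCc2ccccc2)cc1OCc1ccccc1 | intermediate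
8 | methyl 3,4-dihydroxybenzoate | COC(=O)c1ccc(O)c(O)c1 | starting material
9 | methyl 4-(benzyloxy)-3-hydroxybenzoate | COC(=O)c1ccc(OCc2ccccc2)c(O)c1 | intermediate
10 | tert-butyl 4-fluorobenzoate | CC(C)(C)OC(=O)c1ccc(F)cc1 | starting material
11 | methyl 4-(benzyloxy)-3-[4-(tert-butoxycarbonyl)phenoxy]benzoate | COC(=O)c1ccc(OCc2ccccc2)c(Oc2ccc(C(=O)OC(C)(C)C)cc2)c1 | intermediate
12 | 4-[2-(benzyloxy)-5-(methoxycarbonyl)phenoxy]benzoic acid | COC(=O)c1ccc(OCc2ccccc2)c(Oc2ccc(C(=O)O)cc2)c1 | intermediate
13 | methyl 4-(benzyloxy)-3-[4-(chlorocarbonyl)phenoxy]benzoate | COC(=O)c1ccc(OCc2ccccc2)c(Oc2ccc(C(Cl)=O)cc2)c1 | intermediate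
14 | methyl 4-(benzyloxy)-3-(4-{3-[2,4-bis(benzyloxy)-6-bromophenyl]-3-oxopropanoyl}phenoxy)benzoate | COC(=O)c1ccc(OCc2ccccc2)c(Oc2ccc(C(=O)CC(=O)c3c(Br)cc(OCc4ccccc4)cc3OCc3ccccc3)cc2)c1 | intermediate
15 | 1-[2-(benzyloxy)-6-bromo-4-methoxyphenyl]-3-[4-(benzyloxy)-3-(4-{3-[2,4-bis(benzyloxy)-6-bromophenyl]-3-oxopropanoyl}phenoxy)phenyl]propane-1,3-dione | COc1cc(OCc2ccccc2)c(C(=O)CC(=O)c2ccc(OCc3ccccc3)c(Oc3ccc(C(=O)CC(=O)c4c(Br)cc(OCc5ccccc5)cc4OCc4ccccc4)cc3)c2)c(Br)c1 | intermediate
16 | (1S,3S)-1-[2-(benzyloxy)-6-bromo-4-methoxyphenyl]-3-[4-(benzyloxy)-3-(4-{(1S,3S)-3-[2,4-bis(benzyloxy)-6-bromophenyl]-1,3-dihydroxypropyl}phenoxy)phenyl]propane-1,3-diol | O[C@H](c1ccc(OCc2ccccc2)c(Oc2ccc([C@@H](O)C[C@H](O)c3c(Br)cc(OCc4ccccc4)cc3OCc3ccccc3)cc2)c1)C[C@H](O)c1c(Br)cc(OC)cc1OCc1ccccc1 | intermediate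
17 | (2S,4S)-5-(benzyloxy)-2-[4-(benzyloxy)-3-{4-[(2S,4S)-5,7-bis(benzyloxy)-4-hydroxy-3,4-dihydro-2H-chromen-2-yl]phenoxy}phenyl]-7-methoxy-3,4-dihydro-2H-chromen-4-ol | COc1cc(OCc2ccccc2)c2c(c1)O[C@H](c1ccc(OCc3ccccc3)c(Oc3ccc([C@@H]4C[C@H](O)c5c(OCc6ccccc6)cc(OCc6ccccc6)cc5O4)cc3)c1)C[C@@H]2O | intermediate
18 | (2S)-5-(benzyloxy)-2-[4-(benzyloxy)-3-{4-[(2S)-5,7-bis(benzyloxy)-4-oxo-3,4-dihydro-2H-chromen-2-yl]phenoxy}phenyl]-7-methoxy-2,3-dihydro-4H-chromen-4-one | COc1cc(OCc2ccccc2)c2c(c1)O[C@H](c1ccc(OCc3ccccc3)c(Oc3ccc([C@@H]4CC(=O)c5c(OCc6ccccc6)cc(OCc6ccccc6)cc5O4)cc3)c1)CC2=O | intermediate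
19 | 7-O-methyltetrahydroochnaflavone | COc1cc(O)c2c(c1)O[C@H](c1ccc(O)c(Oc3ccc([C@@H]4CC(=O)c5c(O)cc(O)cc5O4)cc3)c1)CC2=O | target

## Step count and risks

Total step count: 13 (2 and 13 are formed and used in the same flask). Longest linear sequence: 9 steps (8 → 9 → 11 → 12 → 14 → 15 → 16 → 17 → 18 → 19; steps 5 to 13). The ring A pieces 4 and 7 are made in two steps each and enter at steps 9 and 8.

**Step 11 (key step).** The most likely failure is β-hydride elimination from a palladium alkoxide, either the C2 alkoxide in the productive chelate or the C4 alkoxide in the five-membered chelate. Either would oxidise a carbinol and reduce the aryl bromide. Palladium may also be held back in the five-membered C4 chelate, so the second closure could stay incomplete. The fallback leaves the palladium redox cycle for an Ullmann-type closure. From 16, CuI with 3,4,7,8-tetramethyl-1,10-phenanthroline and Cs2CO3 in toluene at 110 °C should close both rings through a copper alkoxide, which has no easy β-hydride path, and return to the route at 17. No new compound arises: F0.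

**Step 10.** The ring A carbonyls are flanked by bromine and a benzyloxy group, so the transfer hydrogenation may stall after the two unhindered ring B carbonyls have been reduced. Long exposure to the formate medium could also promote ionisation of the electron-rich benzylic carbinols. The fallback separates the two tasks. From 15, the same catalyst at room temperature, stopped after the first two reductions, should give the bis(β-hydroxy ketone) (3S)-1-[2-(benzyloxy)-6-bromo-4-methoxyphenyl]-3-[4-(benzyloxy)-3-(4-{(1S)-3-[2,4-bis(benzyloxy)-6-bromophenyl]-1-hydroxy-3-oxopropyl}phenoxy)phenyl]-3-hydroxypropan-1-one F1. Hydroxyl-directed reduction with Me4NBH(OAc)3 in MeCN–AcOH at −30 °C (Evans–Saksena reduction, hydride delivered intramolecularly from the C2 alkoxyborohydride, 1,3-anti) should then give 16, where the route resumes.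

**Step 9.** Acylation by the electron-rich methyl ester may be slow in a mixture that already holds a lithium diketonate, and on warming, cleavage of the first diketone by alkoxide may compete. The fallback replaces the hard-enolate Claisen condensation by a soft-enolisation acylation with an activated ester. From 14, LiOH in THF–water at room temperature should give 4-(benzyloxy)-3-(4-{3-[2,4-bis(benzyloxy)-6-bromophenyl]-3-oxopropanoyl}phenoxy)benzoic acid F2, the diketone being protected as its enolate. Pentafluorophenol and DCC should convert this into pentafluorophenyl 4-(benzyloxy)-3-(4-{3-[2,4-bis(benzyloxy)-6-bromophenyl]-3-oxopropanoyl}phenoxy)benzoate F3. Treatment of F3 with 4, MgBr2·OEt2 and i-Pr2NEt in CH2Cl2 should then give 15, where the route resumes. The diketone already present should be held as its magnesium chelate, which is a poor nucleophile under these conditions.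

**Step 1.** Acylation may in part go between the two methoxy groups, and the demethylation may be incomplete or may go on to the second methoxy group. The fallback reverses the logic: the methyl group is put on instead of being taken off. From 6, MeI (1 equiv) and K2CO3 in acetone at room temperature should alkylate only the hydroxyl para to the acetyl group, which is not hydrogen-bonded, and give 3 directly. No new compound arises: F0.

**Step 13.** Hydrogenolysis may go beyond the benzyl ethers into the benzylic C2–O1 bonds, which would open the rings. The fallback is non-reductive. From 18, BCl3 with pentamethylbenzene as cation scavenger in CH2Cl2 at −78 °C should remove the four benzyl groups and leave the 7-methoxy group, which is not chelated to the carbonyl, giving 19. No new compound arises: F0.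

## Further compounds

F0 | step 11 | none | none
F1 | step 10 | (3S)-1-[2-(benzyloxy)-6-bromo-4-methoxyphenyl]-3-[4-(benzyloxy)-3-(4-{(1S)-3-[2,4-bis(benzyloxy)-6-bromophenyl]-1-hydroxy-3-oxopropyl}phenoxy)phenyl]-3-hydroxypropan-1-one | COc1cc(OCc2ccccc2)c(C(=O)C[C@H](O)c2ccc(OCc3ccccc3)c(Oc3ccc([C@@H](O)CC(=O)c4c(Br)cc(OCc5ccccc5)cc4OCc4ccccc4)cc3)c2)c(Br)c1
F2 | step 9 | 4-(benzyloxy)-3-(4-{3-[2,4-bis(benzyloxy)-6-bromophenyl]-3-oxopropanoyl}phenoxy)benzoic acid | OC(=O)c1ccc(OCc2ccccc2)c(Oc2ccc(C(=O)CC(=O)c3c(Br)cc(OCc4ccccc4)cc3OCc3ccccc3)cc2)c1
F3 | step 9 | pentafluorophenyl 4-(benzyloxy)-3-(4-{3-[2,4-bis(benzyloxy)-6-bromophenyl]-3-oxopropanoyl}phenoxy)benzoate | O=C(Oc1c(F)c(F)c(F)c(F)c1F)c1ccc(OCc2ccccc2)c(Oc2ccc(C(=O)CC(=O)c3c(Br)cc(OCc4ccccc4)cc3OCc3ccccc3)cc2)c1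
F0 | step 1 | none | none
F0 | step 13 | none | none
A1 | alternative 1 | 2-[4-(benzyloxy)-3-(ethynyloxy)phenyl]-1,3-dioxolane | C#COc1cc(C2OCCO2)ccc1OCc1ccccc1
A2 | alternative 1 | methyl coumalate (methyl 2-oxo-2H-pyran-5-carboxylate) | COC(=O)C1=COC(=O)C=C1
A3 | alternative 1 | methyl 4-[2-(benzyloxy)-5-(1,3-dioxolan-2-yl)phenoxy]benzoate | COC(=O)c1ccc(Oc2cc(C3OCCO3)ccc2OCc2ccccc2)cc1
A4 | alternative 2 | (2S)-7-(benzyloxy)-2-[4-{2-(benzyloxy)-5-[(2S)-6-(diazoacetyl)-4-oxo-3,4-dihydro-2H-pyran-2-yl]phenoxy}phenyl]-5-hydroxy-2,3-dihydro-4H-chromen-4-one | [N-]=[N+]=CC(=O)C1=CC(=O)C[C@@H](c2ccc(OCc3ccccc3)c(Oc3ccc([C@@H]4CC(=O)c5c(O)cc(OCc6ccccc6)cc5O4)cc3)c2)O1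
A5 | alternative 2 | methoxyacetylene | COC#C
A6 | alternative 2 | 4',7''-di-O-benzyl 7-O-methyltetrahydroochnaflavone | COc1cc(O)c2c(c1)O[C@H](c1ccc(OCc3ccccc3)c(Oc3ccc([C@@H]4CC(=O)c5c(O)cc(OCc6ccccc6)cc5O4)cc3)c1)CC2=O
A7 | alternative 3 | bis(diazoketone): 2-diazo-1-{2-[(4-(benzyloxy)-3-{4-[(5-(benzyloxy)-3-[(tert-butyldimethylsilyl)oxy]-2-(diazoacetyl)phenoxy)methyl]phenoxy}phenyl)methoxy]-6-[(tert-butyldimethylsilyl)oxy]-4-methoxyphenyl}ethan-1-one | COc1cc(O[Si](C)(C)C(C)(C)C)c(C(=O)C=[N+]=[N-])c(OCc2ccc(OCc3ccccc3)c(Oc3ccc(COc4cc(OCc5ccccc5)cc(O[Si](C)(C)C(C)(C)C)c4C(=O)C=[N+]=[N-])cc3)c2)c1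
A8 | alternative 3 | 5,5''-bis-O-(tert-butyldimethylsilyl) 4',7''-di-O-benzyl 7-O-methyltetrahydroochnaflavone | COc1cc(O[Si](C)(C)C(C)(C)C)c2c(c1)O[C@H](c1ccc(OCc3ccccc3)c(Oc3ccc([C@@H]4CC(=O)c5c(O[Si](C)(C)C(C)(C)C)cc(OCc6ccccc6)cc5O4)cc3)c1)CC2=O
A9 | alternative 3 | Rh2(PTTL)4, dirhodium tetrakis(N-phthaloyl-tert-leucinate); one enantiomer, its configuration not encoded in the SMILES | CC(C)(C)C(N1C(=O)c2ccccc2C1=O)C(=O)[O-].CC(C)(C)C(N1C(=O)c2ccccc2C1=O)C(=O)[O-].CC(C)(C)C(N1C(=O)c2ccccc2C1=O)C(=O)[O-].CC(C)(C)C(N1C(=O)c2ccccc2C1=O)C(=O)[O-].[Rh+2].[Rh+2]
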